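**Retrosynthetic overview**

1. The target is reached by desilylation and hydrogenolysis of a hexa-O-benzyl 3-O-silyl ketone, whose chromanone ring is closed last, at C4–C4a, by Parham cyclisation of a 2-bromoaryl ether onto the C3 methyl ester.
2. O1–C2 comes from boron-guided syn addition of 2-bromo-3,5-bis(benzyloxy)phenol to the C2–C3 epoxide of a flavan-fused methyl 2-arylbenzofuran-3-carboxylate; a chiral dioxirane chooses the epoxide face.
3. Key disconnection C2–C3: the ester enolate of methyl (7'-aroyloxyflavan-8'-yl)acetate is acylated by its own O7' 4-benzyloxybenzoate, and acid closes the furan ring by cyclodehydration.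
4. That ester derives from tetra-O-benzyl-(2S,3R)-afzelechin by C8' bromination, lithiation and methoxalylation, chelation-controlled O7' debenzylation, deoxygenation and O7' aroylation; the flavan comes from (−)-epiafzelechin by C2' epimerisation and benzylation.
5. Structural feature: the C2–C3 bond shared by the chromanone ring and the dihydrofuran ring joins ketal carbon C2 (O1, O7', ring B) to carbinol carbon C3 (OH, C4, C8') with O1 and 3-OH on one face (trans ring fusion). Ring order: flavan rings (starting material), furan ring (step 9), chromanone ring (step 15).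

Key step: step 9

Locants: O1, C2, C3, C4, C4a–C8a and ring B belong to the chromanone unit of the target; primed locants (O1', C2', C3', C4', C5'–C8') and ring B' belong to the flavan unit. In the benzofuran stage C2 carries ring B and C3 carries the ester, whose carbonyl carbon becomes C4.

Remark: the flavan unit of the target is (2'S,3'R), 2,3-trans, whereas commercial (−)-epiafzelechin is (2R,3R), so the route begins by inverting C2'.

Assumption: one enantiomer of the fructose-derived ketone of step 12 is taken to deliver oxygen to the face of C2=C3 drawn for the epoxide; that enantiomer is chosen by trial.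

**Route**

Step 1
Reactants: 1 (−)-epiafzelechin
Product: 2 (2S,3R)-afzelechin (ent-afzelechin)
Conditions: degassed aq. KH2PO4/Na2HPO4 buffer (pH 7.5), 110 °C, sealed vessel, Ar; reversed-phase chromatography, recovered 1 recycled
Reagents that add atoms: none
Why: In hot neutral water the ring B' phenol opens O1'–C2' to a para-quinone methide that re-closes, which equilibrates C2' alone (C3' stays R) and should favour the 2,3-trans isomer, the known C2 epimerisation of flavan-3-ols.

Step 2
Reactants: 2 (2S,3R)-afzelechin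
Product: 3 (2S,3R)-5,7-bis(benzyloxy)-2-(4-benzyloxyphenyl)chroman-3-ol
Conditions: BnBr (3.3 equiv), K2CO3, DMF, 0 °C → rt, Ar
Reagents that add atoms: benzyl bromide, BrCc1ccccc1
Why: Williamson etherification under carbonate alkylates the three phenols but not the secondary alcohol, and capping the ring B' oxygen shuts off further C2' epimerisation.

Step 3
Reactants: 3 (2S,3R)-5,7-bis(benzyloxy)-2-(4-benzyloxyphenyl)chroman-3-ol
Product: 4 (2S,3R)-3,5,7-tris(benzyloxy)-2-(4-benzyloxyphenyl)chroman
Conditions: NaH, BnBr, Bu4NI (cat.), THF/DMF, 0 °C → rt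
Reagents that add atoms: benzyl bromide, BrCc1ccccc1
Why: Williamson etherification of the C3' alkoxide, with no epimerisable centre left in the molecule.

Step 4
Reactants: 4 (2S,3R)-3,5,7-tris(benzyloxy)-2-(4-benzyloxyphenyl)chroman
Product: 5 (2S,3R)-8-bromo-3,5,7-tris(benzyloxy)-2-(4-benzyloxyphenyl)chroman
Conditions: NBS (1.0 equiv), CH2Cl2, −40 → 0 °C
Reagents that add atoms: N-bromosuccinimide, O=C1CCC(=O)N1Br
Why: Electrophilic aromatic bromination attacks the most electron-rich ring, and 5,7-dialkoxyflavans are brominated at C8' in preference to C6'.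

Step 5
Reactants: 5 (2S,3R)-8-bromo-3,5,7-tris(benzyloxy)-2-(4-benzyloxyphenyl)chroman
Product: 7 methyl 2-oxo-2-[(2S,3R)-3,5,7-tris(benzyloxy)-2-(4-benzyloxyphenyl)chroman-8-yl]acetate, via 8-lithioflavan 6 (not isolated)
Conditions: n-BuLi (1.05 equiv), THF, −78 °C; cannulated into (CO2Me)2 (4 equiv), THF, −78 °C; aq. NH4Cl
Reagents that add atoms: dimethyl oxalate, COC(=O)C(=O)OC
Why: Bromine–lithium exchange gives the C8' aryllithium, and inverse addition to excess oxalate diester stops at the α-keto ester because the tetrahedral adduct persists at −78 °C.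

Step 6
Reactants: 7 methyl 2-oxo-2-[(2S,3R)-3,5,7-tris(benzyloxy)-2-(4-benzyloxyphenyl)chroman-8-yl]acetate
Product: 8 methyl 2-[(2S,3R)-3,5-bis(benzyloxy)-2-(4-benzyloxyphenyl)-7-hydroxychroman-8-yl]-2-oxoacetate
Conditions: MgBr2·OEt2 (3 equiv), toluene/Et2O, 70 °C; 1 M HCl work-up
Reagents that add atoms: none
Why: Magnesium chelated between the C8' ketone oxygen and O7' polarises only that benzyl–oxygen bond for attack by bromide (carbonyl-directed ortho debenzylation), while the O5', O3' and ring B' benzyl ethers lack the chelate.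

Step 7
Reactants: 8 methyl 2-[(2S,3R)-3,5-bis(benzyloxy)-2-(4-benzyloxyphenyl)-7-hydroxychroman-8-yl]-2-oxoacetate
Product: 10 methyl 2-[(2S,3R)-3,5-bis(benzyloxy)-2-(4-benzyloxyphenyl)-7-hydroxychroman-8-yl]acetate, via aryl ethyl carbonate 9 (not isolated)
Conditions: ClCO2Et, Et3N, THF, 0 °C; then NaBH4, THF/H2O, 0 °C → rt; AcOH to pH 6
Reagents that add atoms: none
Why: Borohydride reduces the activated ketone of the phenol carbonate, the carbonate shifts to the new alkoxide and leaves by 1,4-elimination (quinone-methide pathway), and a second hydride adds to the exocyclic carbon; this is the known acid-free reductive deoxygenation of ortho-acylphenols and spares the benzyl ethers and the O1'–C2' bond.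

Step 8
Reactants: 10 methyl 2-[(2S,3R)-3,5-bis(benzyloxy)-2-(4-benzyloxyphenyl)-7-hydroxychroman-8-yl]acetate; 11 4-benzyloxybenzoyl chloride
Product: 12 methyl 2-[(2S,3R)-3,5-bis(benzyloxy)-7-(4-benzyloxybenzoyloxy)-2-(4-benzyloxyphenyl)chroman-8-yl]acetate
Conditions: Et3N, 4-(dimethylamino)pyridine (cat.), CH2Cl2, 0 °C → rt
Reagents that add atoms: none
Why: Amine-catalysed O-acylation of the only free hydroxyl by an acid chloride (Schotten–Baumann-type esterification).

Step 9
Reactants: 12 methyl 2-[(2S,3R)-3,5-bis(benzyloxy)-7-(4-benzyloxybenzoyloxy)-2-(4-benzyloxyphenyl)chroman-8-yl]acetate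
Product: 14 methyl (2S,3R)-3,5-bis(benzyloxy)-2,8-bis(4-benzyloxyphenyl)-3,4-dihydro-2H-furo[2,3-h]chromene-9-carboxylate (flavan-fused methyl 2-arylbenzofuran-3-carboxylate), via β-keto ester 13 (not isolated)
Conditions: LiN(SiMe3)2 (2.2 equiv), THF, −78 → 0 °C; AcOH; then p-TsOH·H2O (cat.), toluene, 80 °C
Reagents that add atoms: none
Why: LiN(SiMe3)2 removes a proton from the arylacetate CH2, and the enolate carbon adds to the carbonyl of the neighbouring O7' 4-benzyloxybenzoate through a five-membered transition state, which forms the C2–C3 bond; the adduct collapses with release of the O7' phenoxide, and the second equivalent of base holds the product as the enolate of 13. This is the ester-enolate form of the Baker–Venkataraman O-to-C acyl shift, followed by the acid cyclodehydration commonly used for benzofurans. The furan ring is traversed first in the 5-exo-trig acyl transfer and is fixed in the acid stage by 5-exo-trig addition of the O7' hydroxyl of 13 to the aryl ketone, with loss of water from the hemiketal driven by aromatisation. No stereocentre is created, and C2' and C3' cannot epimerise in either stage because the ring B' oxygen is benzylated. The step needs chemoselective enolisation and C-acylation at the crowded C8' side chain: the aroyl group has no α-hydrogen, the amide base is non-nucleophilic, only one CH2 is acidic, and the tether fixes the site of acylation.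

Step 10
Reactants: 15 3,5-bis(benzyloxy)phenol
Product: 16 2-bromo-3,5-bis(benzyloxy)phenol
Conditions: NBS (1.0 equiv), i-Pr2NH (cat.), CH2Cl2, −78 → 0 °C
Reagents that add atoms: N-bromosuccinimide, O=C1CCC(=O)N1Br
Why: Amine-mediated bromination delivers bromine ortho to the phenolic hydroxyl through a hydrogen-bonded N-bromoamine, and the monobromide is separated from any para isomer.

Step 11
Reactants: 16 2-bromo-3,5-bis(benzyloxy)phenol (2 equiv)
Product: 17 bis[2-bromo-3,5-bis(benzyloxy)phenyl] phenylboronate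
Conditions: PhB(OH)2 (1 equiv), toluene, reflux, Dean–Stark; solution used directly
Reagents that add atoms: phenylboronic acid, OB(O)c1ccccc1
Why: Azeotropic condensation of a boronic acid with two equivalents of a phenol gives the diaryl boronate, which is moisture-sensitive and is therefore used as its toluene solution.

Step 12
Reactants: 14 flavan-fused methyl 2-arylbenzofuran-3-carboxylate
Product: 18 C2–C3 epoxide of 14 (epoxide oxygen on the face that later carries O1 and the C3 hydroxyl)
Conditions: 4,5-di-O-acetyl-1,2-O-isopropylidene-β-erythro-2,3-hexodiulo-2,6-pyranose (0.3 equiv, used as whichever enantiomer delivers 18), 2KHSO5·KHSO4·K2SO4, NaHCO3, Bu4NHSO4 (cat.), MeCN/dimethoxymethane–aq. Na2EDTA, 0 °C; cold toluene extraction, K2CO3-dried solution used at once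
Reagents that add atoms: potassium peroxymonosulfate, OOS(=O)(=O)[O-].[K+]
Why: Proposed new method: a dioxirane formed catalytically from the chiral ketone and KHSO5 transfers oxygen through a concerted spiro transition state to the C2=C3 bond, which keeps enol-ether nucleophilicity while the C3 ester (as in isolable flavone 2,3-epoxides) tempers ionisation of the product at C2, and the catalyst rather than the remote flavan centres is expected to choose the face and so set C2 and C3 together; the closest known reactions are dimethyldioxirane epoxidation of 2,3-disubstituted benzofurans and flavones and the chiral-ketone (Shi) epoxidation of α,β-unsaturated esters.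

Step 13
Reactants: 18 C2–C3 epoxide of 14; 17 bis[2-bromo-3,5-bis(benzyloxy)phenyl] phenylboronate (1.5 equiv)
Product: 20 syn aryloxy alcohol (C2 bears the 2-bromo-3,5-bis(benzyloxy)phenoxy group cis to the C3 hydroxyl; C3 also bears CO2Me), via C3 boronate 19 (not isolated)
Conditions: toluene/CH2Cl2, 4 Å molecular sieves, −40 → 0 °C; aq. NaHCO3/sorbitol work-up
Reagents that add atoms: none
Why: Proposed new method: the Lewis-acidic boron of 17 binds the epoxide oxygen, C2–O ionises to an oxocarbenium ion stabilised by O7' and ring B and held as a contact ion pair with the tetracoordinate borate on the C3 oxygen, and an aryloxy ligand passes from boron to C2 on the face the epoxide oxygen has just left (SNi-type collapse), so that O1 and the C3 oxygen end up syn with retention at both carbons; the closest known reaction is the boron-mediated delivery of boronic or borinic ester-bound alcohols to 1,2-anhydro sugars, which gives 1,2-cis glycosides.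

Step 14
Reactants: 20 syn aryloxy alcohol
Product: 21 C3 trimethylsilyl ether of 20
Conditions: 1-(trimethylsilyl)imidazole, CH2Cl2, rt
Reagents that add atoms: 1-(trimethylsilyl)imidazole, C[Si](C)(C)n1ccnc1
Why: Silyl transfer from the N-silylimidazole caps the tertiary hydroxyl under non-acidic conditions, which removes the only acidic proton before the organolithium step without ionising the mixed ketal at C2.

Step 15
Reactants: 21 C3 trimethylsilyl ether of 20
Product: 23 hexa-O-benzyl 3-O-trimethylsilyl derivative of the target (chromanone ring closed), via aryllithium 22 (not isolated)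
Conditions: t-BuLi (2.0 equiv), THF, −100 → −40 °C; aq. NH4Cl
Reagents that add atoms: none
Why: Parham cyclisation: bromine–lithium exchange at −100 °C outruns attack on the hindered tertiary ester, and the aryllithium ortho to O1 acylates intramolecularly (6-exo-trig) to form C4–C4a while C2 and C3 are untouched, so the syn O1/C3–O relationship becomes the trans ring fusion.

Step 16
Reactants: 23 hexa-O-benzyl 3-O-trimethylsilyl derivative of the target
Product: 24 hexa-O-benzyl derivative of the target (free C3 hydroxyl)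
Conditions: HF·pyridine, pyridine, THF, 0 °C
Reagents that add atoms: none
Why: Buffered fluoride cleaves the tertiary trimethylsilyl ether without the base that could start an α-ketol rearrangement and without acid strong enough to ionise the ketal carbon.

Step 17
Reactants: 24 hexa-O-benzyl derivative of the target
Product: 25 CNP0146414.2
Conditions: H2 (1 atm), Pd(OH)2/C, EtOAc/MeOH, rt; filtration under Ar
Reagents that add atoms: none
Why: Neutral hydrogenolysis removes the six benzyl ethers, and the hydrogen-bonded aryl ketone, the fully substituted ketal carbon and all four stereocentres are expected to be unaffected.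

**Compound list**

1 | (−)-epiafzelechin, (2R,3R)-2-(4-hydroxyphenyl)chroman-3,5,7-triol | O[C@@H]1Cc2c(O)cc(O)cc2O[C@@H]1c1ccc(O)cc1 | starting material
2 | (2S,3R)-afzelechin (ent-afzelechin), 2,3-trans | Oc1cc(O)c2c(c1)O[C@@H](c1ccc(O)cc1)[C@H](O)C2 | intermediate
3 | (2S,3R)-5,7-bis(benzyloxy)-2-(4-benzyloxyphenyl)chroman-3-ol | c1c(OCc9ccccc9)cc(OCc9ccccc9)c2c1O[C@@H](c3ccc(OCc9ccccc9)cc3)[C@H](O)C2 | intermediate
4 | (2S,3R)-3,5,7-tris(benzyloxy)-2-(4-benzyloxyphenyl)chroman | c1c(OCc9ccccc9)cc(OCc9ccccc9)c2c1O[C@@H](c3ccc(OCc9ccccc9)cc3)[C@H](OCc9ccccc9)C2 | intermediate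
5 | (2S,3R)-8-bromo-3,5,7-tris(benzyloxy)-2-(4-benzyloxyphenyl)chroman | Brc1c(OCc9ccccc9)cc(OCc9ccccc9)c2c1O[C@@H](c3ccc(OCc9ccccc9)cc3)[C@H](OCc9ccccc9)C2 | intermediate
6 | 8-lithio derivative of 4 (formed in situ) | [Li]c1c(OCc9ccccc9)cc(OCc9ccccc9)c2c1O[C@@H](c3ccc(OCc9ccccc9)cc3)[C@H](OCc9ccccc9)C2 | intermediate
7 | methyl 2-oxo-2-[(2S,3R)-3,5,7-tris(benzyloxy)-2-(4-benzyloxyphenyl)chroman-8-yl]acetate | COC(=O)C(=O)c1c(OCc9ccccc9)cc(OCc9ccccc9)c2c1O[C@@H](c3ccc(OCc9ccccc9)cc3)[C@H](OCc9ccccc9)C2 | intermediate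
8 | methyl 2-[(2S,3R)-3,5-bis(benzyloxy)-2-(4-benzyloxyphenyl)-7-hydroxychroman-8-yl]-2-oxoacetate | COC(=O)C(=O)c1c(O)cc(OCc9ccccc9)c2c1O[C@@H](c3ccc(OCc9ccccc9)cc3)[C@H](OCc9ccccc9)C2 | intermediate
9 | 7-O-ethoxycarbonyl derivative of 8 (formed in situ) | COC(=O)C(=O)c1c(OC(=O)OCC)cc(OCc9ccccc9)c2c1O[C@@H](c3ccc(OCc9ccccc9)cc3)[C@H](OCc9ccccc9)C2 | intermediate
10 | methyl 2-[(2S,3R)-3,5-bis(benzyloxy)-2-(4-benzyloxyphenyl)-7-hydroxychroman-8-yl]acetate | COC(=O)Cc1c(O)cc(OCc9ccccc9)c2c1O[C@@H](c3ccc(OCc9ccccc9)cc3)[C@H](OCc9ccccc9)C2 | intermediate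
11 | 4-benzyloxybenzoyl chloride | O=C(Cl)c1ccc(OCc2ccccc2)cc1 | starting material
12 | methyl 2-[(2S,3R)-3,5-bis(benzyloxy)-7-(4-benzyloxybenzoyloxy)-2-(4-benzyloxyphenyl)chroman-8-yl]acetate (key-step precursor) | COC(=O)Cc1c(OC(=O)c4ccc(OCc9ccccc9)cc4)cc(OCc9ccccc9)c2c1O[C@@H](c3ccc(OCc9ccccc9)cc3)[C@H](OCc9ccccc9)C2 | intermediate
13 | methyl 3-(4-benzyloxyphenyl)-3-oxo-2-[(2S,3R)-3,5-bis(benzyloxy)-2-(4-benzyloxyphenyl)-7-hydroxychroman-8-yl]propanoate (β-keto ester, α-carbon labile, formed in situ) | COC(=O)C(C(=O)c4ccc(OCc9ccccc9)cc4)c1c(O)cc(OCc9ccccc9)c2c1O[C@@H](c3ccc(OCc9ccccc9)cc3)[C@H](OCc9ccccc9)C2 | intermediate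
14 | methyl (2S,3R)-3,5-bis(benzyloxy)-2,8-bis(4-benzyloxyphenyl)-3,4-dihydro-2H-furo[2,3-h]chromene-9-carboxylate (key-step product) | COC(=O)c1c(-c4ccc(OCc9ccccc9)cc4)oc5cc(OCc9ccccc9)c2c(c51)O[C@@H](c3ccc(OCc9ccccc9)cc3)[C@H](OCc9ccccc9)C2 | intermediate
15 | 3,5-bis(benzyloxy)phenol | Oc1cc(OCc2ccccc2)cc(OCc2ccccc2)c1 | starting material
16 | 2-bromo-3,5-bis(benzyloxy)phenol | Oc1cc(OCc2ccccc2)cc(OCc2ccccc2)c1Br | intermediate
17 | bis[2-bromo-3,5-bis(benzyloxy)phenyl] phenylboronate | Brc1c(OCc9ccccc9)cc(OCc9ccccc9)cc1OB(c1ccccc1)Oc1cc(OCc9ccccc9)cc(OCc9ccccc9)c1Br | intermediate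
18 | C2–C3 epoxide of 14, oxygen on the face later occupied by O1 and 3-OH | COC(=O)[C@@]12O[C@]1(c4ccc(OCc9ccccc9)cc4)Oc4cc(OCc9ccccc9)c5c(c42)O[C@@H](c3ccc(OCc9ccccc9)cc3)[C@H](OCc9ccccc9)C5 | intermediate
19 | C3–O boronate of 20, B bearing phenyl and one 2-bromo-3,5-bis(benzyloxy)phenoxy group (formed in situ) | Brc1c(OCc9ccccc9)cc(OCc9ccccc9)cc1O[C@]2(c4ccc(OCc9ccccc9)cc4)Oc4cc(OCc9ccccc9)c5c(c4[C@]2(C(=O)OC)OB(c6ccccc6)Oc6cc(OCc9ccccc9)cc(OCc9ccccc9)c6Br)O[C@@H](c3ccc(OCc9ccccc9)cc3)[C@H](OCc9ccccc9)C5 | intermediate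
20 | syn aryloxy alcohol: 2-(4-benzyloxyphenyl)-2-[2-bromo-3,5-bis(benzyloxy)phenoxy]-3-hydroxy-2,3-dihydrofuran fused at C7'–C8' of the flavan, methyl ester on C3, aryloxy and hydroxyl cis | Brc1c(OCc9ccccc9)cc(OCc9ccccc9)cc1O[C@]2(c4ccc(OCc9ccccc9)cc4)Oc4cc(OCc9ccccc9)c5c(c4[C@]2(C(=O)OC)O)O[C@@H](c3ccc(OCc9ccccc9)cc3)[C@H](OCc9ccccc9)C5 | intermediate
21 | C3 trimethylsilyl ether of 20 | Brc1c(OCc9ccccc9)cc(OCc9ccccc9)cc1O[C@]2(c4ccc(OCc9ccccc9)cc4)Oc4cc(OCc9ccccc9)c5c(c4[C@]2(C(=O)OC)O[Si](C)(C)C)O[C@@H](c3ccc(OCc9ccccc9)cc3)[C@H](OCc9ccccc9)C5 | intermediate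
22 | aryllithium from 21, Li in place of Br (formed in situ) | [Li]c1c(OCc9ccccc9)cc(OCc9ccccc9)cc1O[C@]2(c4ccc(OCc9ccccc9)cc4)Oc4cc(OCc9ccccc9)c5c(c4[C@]2(C(=O)OC)O[Si](C)(C)C)O[C@@H](c3ccc(OCc9ccccc9)cc3)[C@H](OCc9ccccc9)C5 | intermediate
23 | hexa-O-benzyl 3-O-trimethylsilyl derivative of the target | O=C1c2c(OCc9ccccc9)cc(OCc9ccccc9)cc2O[C@]2(c3ccc(OCc9ccccc9)cc3)Oc3cc(OCc9ccccc9)c4c(c3[C@@]12O[Si](C)(C)C)O[C@@H](c1ccc(OCc9ccccc9)cc1)[C@H](OCc9ccccc9)C4 | intermediate
24 | hexa-O-benzyl derivative of the target | O=C1c2c(OCc9ccccc9)cc(OCc9ccccc9)cc2O[C@]2(c3ccc(OCc9ccccc9)cc3)Oc3cc(OCc9ccccc9)c4c(c3[C@@]12O)O[C@@H](c1ccc(OCc9ccccc9)cc1)[C@H](OCc9ccccc9)C4 | intermediate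
25 | CNP0146414.2: (2S,3R)-3,5,7-trihydroxy-2-(4-hydroxyphenyl)chroman-4-one unit joined through C3–C8' and C2–O7' to (2'S,3'R)-afzelechin, O1 and 3-OH syn | O=C1c2c(O)cc(O)cc2O[C@]2(c3ccc(O)cc3)Oc3cc(O)c4c(c3[C@@]12O)O[C@@H](c1ccc(O)cc1)[C@H](O)C4 | target

**Step count and risks**

Total step count: 17. Longest linear sequence: 15 steps (steps 1–9 and 12–17).

Steps most likely to fail:

1. Step 12 (labelled). Oxygen transfer to the ester-deactivated furan double bond may be slower than self-destruction of the chiral ketone, face selection may be poor, and the epoxide may be opened by water before it is extracted. The fallback sets out from 14: anhydrous dimethyldioxirane in acetone/CH2Cl2 at −20 °C, the established reagent for 2,3-disubstituted benzofurans and flavones, should give 18 together with the diastereomeric epoxide F1 with no water present. The route is rejoined at 18, carried as this mixture. In step 13 F1 becomes the diastereomeric syn aryloxy alcohol F2, which is removed from 20 by chromatography; the two are diastereomers because the flavan unit is enantiopure.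

2. Step 13 (labelled). The oxocarbenium ion may escape from the ion pair and be captured on either face, the boronate may be too weak a Lewis acid to open the epoxide, or the epoxide may first open at C3–O and lose the C3 configuration. The fallback sets out from 18: free phenol 16 with catalytic pyridinium p-toluenesulfonate in toluene at −20 °C. This is the ordinary acid-catalysed opening of an aryl-substituted epoxide at its cation-stabilised carbon, which for such epoxides tends to favour syn adducts by ion-pair collapse. It should give 20 together with the C2-epimeric anti aryloxy alcohol F3, which is separated by chromatography and can be returned to the same acid for re-equilibration at the ketal carbon. The route is rejoined at 20.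

3. Step 15. The chromanone ring has to close trans to the dihydrofuran ring, so acylation by the ester on the opposite face may be slower than protonation or intermolecular attack of the aryllithium. The fallback sets out from 21: DIBAL-H at −78 °C should reduce the hindered ester to the aldehyde F4. An intramolecular Nozaki–Hiyama–Kishi reaction (CrCl2, NiCl2 cat., DMF, rt) then lets a long-lived, non-basic arylchromium reagent add to the more reactive aldehyde, giving the cyclic carbinol F5 (either C4 epimer). Dess–Martin periodinane should oxidise F5 to 23, where the route is rejoined.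

Further compounds
F1 | step 12 | diastereomeric epoxide (oxygen on the opposite face of C2–C3) | COC(=O)[C@]12O[C@@]1(c4ccc(OCc9ccccc9)cc4)Oc4cc(OCc9ccccc9)c5c(c42)O[C@@H](c3ccc(OCc9ccccc9)cc3)[C@H](OCc9ccccc9)C5
F2 | step 12 | diastereomeric syn aryloxy alcohol (C2 and C3 both inverted relative to 20) | Brc1c(OCc9ccccc9)cc(OCc9ccccc9)cc1O[C@@]2(c4ccc(OCc9ccccc9)cc4)Oc4cc(OCc9ccccc9)c5c(c4[C@@]2(C(=O)OC)O)O[C@@H](c3ccc(OCc9ccccc9)cc3)[C@H](OCc9ccccc9)C5
F3 | step 13 | C2-epimeric anti aryloxy alcohol (aryloxy group trans to the C3 hydroxyl) | Brc1c(OCc9ccccc9)cc(OCc9ccccc9)cc1O[C@@]2(c4ccc(OCc9ccccc9)cc4)Oc4cc(OCc9ccccc9)c5c(c4[C@]2(C(=O)OC)O)O[C@@H](c3ccc(OCc9ccccc9)cc3)[C@H](OCc9ccccc9)C5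
F4 | step 15 | aldehyde (CHO in place of CO2Me in 21) | Brc1c(OCc9ccccc9)cc(OCc9ccccc9)cc1O[C@]2(c4ccc(OCc9ccccc9)cc4)Oc4cc(OCc9ccccc9)c5c(c4[C@]2(C=O)O[Si](C)(C)C)O[C@@H](c3ccc(OCc9ccccc9)cc3)[C@H](OCc9ccccc9)C5
F5 | step 15 | cyclic carbinol (C4 hydroxyl in place of the C4 ketone of 23, C4 epimers) | OC1c2c(OCc9ccccc9)cc(OCc9ccccc9)cc2O[C@]2(c3ccc(OCc9ccccc9)cc3)Oc3cc(OCc9ccccc9)c4c(c3[C@@]12O[Si](C)(C)C)O[C@@H](c1ccc(OCc9ccccc9)cc1)[C@H](OCc9ccccc9)C4
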